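The route rests on cutting C13–C14 (chain numbered from the ketone carbon C1), the bond from the doubly allylic methylene C13 to the olefinic carbon C14. The key step exploits the all-Z, methylene-interrupted C5–C15 tetraene. Each alkene is carried as an alkyne, so C14 becomes the terminal carbon of (R)-hept-1-yn-4-ol. C13 becomes a primary propargylic bromide at the end of a C1–C13 triynone that already bears the MOM-masked phloroglucinol ring. One CuI-mediated alkynyl–propargyl coupling, tolerant of the free C17 hydroxyl, completes the C26 skeleton as a skipped tetrayne. A single fourfold semihydrogenation then sets all four Z alkenes, and mild acid frees the three phenols.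

Key step: step 8

Remark: the only stereocentre of the target, C17, is R. Enantiopure (R)-2-propyloxirane is taken as a commercial starting material.

Step 1
Reactants: 1 phloroglucinol (benzene-1,3,5-triol)
Product: 2 1,3,5-tris(methoxymethoxy)benzene
Conditions: NaH (3.6 equiv), MOMCl (3.6 equiv), DMF, 0 °C to rt
Reagents that add atoms: chloromethyl methyl ether (MOMCl), COCCl
Why: Williamson-type O-alkylation of the phenoxides with the hard electrophile MOMCl should give the tris-acetal, which withstands organolithium, carbonate/copper and hydrogenation conditions and later directs the lithiation.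

Step 2
Reactants: 3 hex-5-ynoic acid
Product: 5 N-methoxy-N-methylhex-5-ynamide, via acyl imidazolide 4 (not isolated)
Conditions: CDI (1.1 equiv), CH2Cl2, rt, 1 h; then MeNHOMe·HCl (1.2 equiv), rt
Reagents that add atoms: N,O-dimethylhydroxylamine hydrochloride, CNOC.Cl; 1,1'-carbonyldiimidazole (CDI), O=C(n1ccnc1)n1ccnc1 (its imidazole stands only in 4)
Why: CDI activation gives acyl imidazolide 4, which acylates the hydroxylamine nitrogen (amide formation by way of an acyl imidazole), while the terminal alkyne is a spectator.

Step 3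
Reactants: 2 1,3,5-tris(methoxymethoxy)benzene; 5 N-methoxy-N-methylhex-5-ynamide
Product: 8 1-[2,4,6-tris(methoxymethoxy)phenyl]hex-5-yn-1-one, via aryllithium 6 (not isolated), via dilithiated tetrahedral adduct 7 (not isolated)
Conditions: 2 (2.4 equiv), n-BuLi (2.2 equiv), THF, 0 °C, 1 h; then 5 (1.0 equiv), −78 °C to 0 °C; then H2O
Reagents that add atoms: n-butyllithium, [Li]CCCC (its lithium stands only in 6 and 7)
Why: Directed ortho-metalation between two MOM ethers gives 6, one equivalent of which takes the alkynyl proton while a second adds to the amide (Weinreb ketone synthesis), and the chelated adduct 7 holds until the aqueous quench so that no second addition can occur.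

Step 4
Reactants: 9 prop-2-yn-1-ol; 10 1,4-dichlorobut-2-yne
Product: 12 7-chlorohepta-2,5-diyn-1-ol, via cuprous acetylide 11 (not isolated)
Conditions: 10 (4 equiv), CuI (10 mol %), nBu4NCl (1 equiv), K2CO3 (1.5 equiv), DMF, 0 °C to rt, argon; excess 10 recovered by distillation
Reagents that add atoms: CuI, [Cu]I (its copper stands only in 11)
Why: This is a copper-catalysed coupling of a terminal alkyne with a propargylic halide under solid–liquid phase-transfer conditions, in which the fourfold excess of the symmetrical dichloride 10 should make single substitution dominant and the chloride-rich medium keeps the remaining leaving group defined.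

Step 5
Reactants: 8 1-[2,4,6-tris(methoxymethoxy)phenyl]hex-5-yn-1-one; 12 7-chlorohepta-2,5-diyn-1-ol
Product: 15 13-hydroxy-1-[2,4,6-tris(methoxymethoxy)phenyl]trideca-5,8,11-triyn-1-one, via cuprous acetylide 13 (not isolated), via diyne iodide 14 (not isolated)
Conditions: 12 (1.2 equiv), CuI (1.0 equiv), NaI (1.2 equiv), Cs2CO3 (1.2 equiv), DMF, rt, argon, dark
Reagents that add atoms: CuI, [Cu]I (its copper stands only in 13); NaI, [Na+].[I-] (its iodine stands only in 14)
Why: This is the same copper-mediated alkynyl–propargyl coupling, now with Finkelstein activation of chloride 12 to iodide 14, which acetylide 13 displaces at the primary carbon, while the free primary alcohol, the hindered ketone and the MOM ethers are inert to Cs2CO3 in DMF.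

Step 6
Reactants: 15 13-hydroxy-1-[2,4,6-tris(methoxymethoxy)phenyl]trideca-5,8,11-triyn-1-one
Product: 16 13-bromo-1-[2,4,6-tris(methoxymethoxy)phenyl]trideca-5,8,11-triyn-1-one
Conditions: CBr4 (1.3 equiv), PPh3 (1.3 equiv), CH2Cl2, −20 °C to 0 °C, argon
Reagents that add atoms: carbon tetrabromide, BrC(Br)(Br)Br
Why: The Appel reaction is a neutral SN2 bromination of a primary alcohol and should spare the base-sensitive skipped triyne, the ketone and the acetals.

Step 7
Reactants: 17 (R)-2-propyloxirane; 18 lithium acetylide–ethylenediamine complex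
Product: 19 (4R)-hept-1-yn-4-ol
Conditions: 18 (1.5 equiv), DMSO, 0 °C to rt; then H2O
Reagents that add atoms: none
Why: SN2 opening of the terminal epoxide at its unsubstituted carbon by the acetylide leaves the C–O bond of the stereocentre untouched, so the R configuration of 17 becomes that of C17.

Step 8
Reactants: 16 13-bromo-1-[2,4,6-tris(methoxymethoxy)phenyl]trideca-5,8,11-triyn-1-one; 19 (4R)-hept-1-yn-4-ol
Product: 22 (17R)-17-hydroxy-1-[2,4,6-tris(methoxymethoxy)phenyl]icosa-5,8,11,14-tetrayn-1-one, via cuprous acetylide 20 (not isolated), via triyne iodide 21 (not isolated)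
Conditions: 19 (1.2 equiv), CuI (1.1 equiv), NaI (1.1 equiv), Cs2CO3 (1.1 equiv), DMF, 0 °C to rt, argon, dark; product taken on at once
Reagents that add atoms: CuI, [Cu]I (its copper stands only in 20); NaI, [Na+].[I-] (its iodine stands only in 21)
Why: Cs2CO3 and CuI turn the terminal alkyne of 19 into cuprous acetylide 20 while NaI converts bromide 16 into the more reactive iodide 21 (Finkelstein exchange), and 20 then displaces iodide at the primary propargylic carbon C13, which forms C13–C14 and gives CuI back. The closest known reaction type is the copper-mediated coupling of terminal alkynes with propargylic halides in DMF with a carbonate base, the standard entry to skipped diynes and polyynes of the polyunsaturated fatty acid series. No ring is closed and no stereocentre is made, and C17 lies three bonds from the reacting carbon and keeps its R configuration. The step needs carbon over oxygen alkylation, which is secured because the carbonate cannot deprotonate the secondary alcohol, only the copper-bound carbon is nucleophilic and the three phenols are masked as MOM ethers. It needs direct substitution over attack at the distal alkyne carbon (allene formation), which the unhindered primary CH2 and the internal, alkyl-capped alkyne of 21 favour. The weak base, low temperature, darkness and argon hold back propargyl–allene isomerisation of the acidic doubly propargylic CH2 groups and oxidative (Glaser-type) alkyne homocoupling.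

Step 9
Reactants: 22 (17R)-17-hydroxy-1-[2,4,6-tris(methoxymethoxy)phenyl]icosa-5,8,11,14-tetrayn-1-one
Product: 23 (5Z,8Z,11Z,14Z,17R)-17-hydroxy-1-[2,4,6-tris(methoxymethoxy)phenyl]icosa-5,8,11,14-tetraen-1-one
Conditions: H2 (1 atm), Pd/CaCO3 poisoned with Pb(OAc)2 (Lindlar catalyst), quinoline, EtOAc–2-methylbut-2-ene, 0 to 10 °C, followed by NMR of aliquots
Reagents that add atoms: none
Why: In the Lindlar semihydrogenation, syn delivery of H2 on the lead- and quinoline-poisoned palladium surface should turn each of the four alkynes into a Z alkene, while the ketone, the MOM ethers and the C17 carbinol are not touched.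

Step 10
Reactants: 23 (5Z,8Z,11Z,14Z,17R)-17-hydroxy-1-[2,4,6-tris(methoxymethoxy)phenyl]icosa-5,8,11,14-tetraen-1-one
Product: 24 (5Z,8Z,11Z,14Z,17R)-17-hydroxy-1-(2,4,6-trihydroxyphenyl)icosa-5,8,11,14-tetraen-1-one
Conditions: HCl (about 1 M in MeOH), 35 °C, argon
Reagents that add atoms: none
Why: Acid-catalysed acetal exchange with methanol removes the three MOM groups as dimethoxymethane, while the isolated Z alkenes, the doubly allylic CH2 groups and the secondary alcohol are stable to dilute methanolic HCl.

Compound list
1 | phloroglucinol (benzene-1,3,5-triol) | Oc1cc(O)cc(O)c1 | starting material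
2 | 1,3,5-tris(methoxymethoxy)benzene | COCOc1cc(OCOC)cc(OCOC)c1 | intermediate
3 | hex-5-ynoic acid | C#CCCCC(=O)O | starting material
4 | 1-(1H-imidazol-1-yl)hex-5-yn-1-one (acyl imidazolide) | C#CCCCC(=O)n1ccnc1 | intermediate
5 | N-methoxy-N-methylhex-5-ynamide | C#CCCCC(=O)N(C)OC | intermediate
6 | 2,4,6-tris(methoxymethoxy)phenyllithium | [Li]c1c(OCOC)cc(OCOC)cc1OCOC | intermediate
7 | dilithiated tetrahedral adduct of 6 and 5 (lithium alkoxide and lithium acetylide) | [Li]C#CCCCC(O[Li])(N(C)OC)c1c(OCOC)cc(OCOC)cc1OCOC | intermediate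
8 | 1-[2,4,6-tris(methoxymethoxy)phenyl]hex-5-yn-1-one | C#CCCCC(=O)c1c(OCOC)cc(OCOC)cc1OCOC | intermediate
9 | prop-2-yn-1-ol | C#CCO | starting material
10 | 1,4-dichlorobut-2-yne | ClCC#CCCl | starting material
11 | cuprous acetylide of prop-2-yn-1-ol | OCC#C[Cu] | intermediate
12 | 7-chlorohepta-2,5-diyn-1-ol | OCC#CCC#CCCl | intermediate
13 | cuprous acetylide of 8 | [Cu]C#CCCCC(=O)c1c(OCOC)cc(OCOC)cc1OCOC | intermediate
14 | 7-iodohepta-2,5-diyn-1-ol | OCC#CCC#CCI | intermediate
15 | 13-hydroxy-1-[2,4,6-tris(methoxymethoxy)phenyl]trideca-5,8,11-triyn-1-one | OCC#CCC#CCC#CCCCC(=O)c1c(OCOC)cc(OCOC)cc1OCOC | intermediate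
16 | 13-bromo-1-[2,4,6-tris(methoxymethoxy)phenyl]trideca-5,8,11-triyn-1-one | BrCC#CCC#CCC#CCCCC(=O)c1c(OCOC)cc(OCOC)cc1OCOC | intermediate
17 | (R)-2-propyloxirane | CCC[C@@H]1CO1 | starting material
18 | lithium acetylide–ethylenediamine complex | [Li]C#C.NCCN | starting material
19 | (4R)-hept-1-yn-4-ol | CCC[C@@H](O)CC#C | intermediate
20 | cuprous acetylide of 19 | CCC[C@@H](O)CC#C[Cu] | intermediate
21 | 13-iodo-1-[2,4,6-tris(methoxymethoxy)phenyl]trideca-5,8,11-triyn-1-one | ICC#CCC#CCC#CCCCC(=O)c1c(OCOC)cc(OCOC)cc1OCOC | intermediate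
22 | (17R)-17-hydroxy-1-[2,4,6-tris(methoxymethoxy)phenyl]icosa-5,8,11,14-tetrayn-1-one | CCC[C@@H](O)CC#CCC#CCC#CCC#CCCCC(=O)c1c(OCOC)cc(OCOC)cc1OCOC | intermediate
23 | (5Z,8Z,11Z,14Z,17R)-17-hydroxy-1-[2,4,6-tris(methoxymethoxy)phenyl]icosa-5,8,11,14-tetraen-1-one | CCC[C@@H](O)C/C=C\C/C=C\C/C=C\C/C=C\CCCC(=O)c1c(OCOC)cc(OCOC)cc1OCOC | intermediate
24 | (5Z,8Z,11Z,14Z,17R)-17-hydroxy-1-(2,4,6-trihydroxyphenyl)icosa-5,8,11,14-tetraen-1-one | CCC[C@@H](O)C/C=C\C/C=C\C/C=C\C/C=C\CCCC(=O)c1c(O)cc(O)cc1O | target

Total step count: 10. Longest linear sequence: 7 steps (1, 3, 5, 6, 8, 9, 10).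

Steps most likely to fail

1. Step 9. Over-reduction and incomplete reduction may run side by side on four alkynes, together with some Z to E drift, which would give mixtures that are hard to separate.
Fallback: the reduction is split in two, and the union becomes an alkynyl–allyl instead of an alkynyl–propargyl coupling. It sets out from 15. The three alkynes are semihydrogenated at the stage of the polar alcohol (H2, Pd/CaCO3 poisoned with Pb(OAc)2, quinoline). There, chromatography on AgNO3-impregnated silica can remove over-reduced material, and the product is (5Z,8Z,11Z)-13-hydroxy-1-[2,4,6-tris(methoxymethoxy)phenyl]trideca-5,8,11-trien-1-one F1. An Appel reaction (CBr4, PPh3, CH2Cl2) gives the Z-allylic bromide (5Z,8Z,11Z)-13-bromo-1-[2,4,6-tris(methoxymethoxy)phenyl]trideca-5,8,11-trien-1-one F2. Copper-catalysed coupling of 19 with this bromide (CuI, K2CO3, nBu4NBr, DMF) makes the same C13–C14 bond by direct substitution at the primary allylic carbon. It gives (5Z,8Z,11Z,17R)-17-hydroxy-1-[2,4,6-tris(methoxymethoxy)phenyl]icosa-5,8,11-trien-14-yn-1-one F3. The single remaining alkyne is then semihydrogenated, and the fallback comes back to the route at 23.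

2. Step 8. The triyne bromide may undergo base-induced propargyl–allene isomerisation and decompose before it couples. Attack at the distal alkyne carbon and oxidative homocoupling of the alkynol are further risks.
Fallback: a two-plus-two assembly that never needs a triyne halide. It sets out from 19 and 8.
- 19 is coupled with commercial 3-bromo-1-(trimethylsilyl)prop-1-yne (CuI, Cs2CO3, DMF), which makes the C13–C14 bond on a small, robust bromide and gives (4R)-10-(trimethylsilyl)deca-6,9-diyn-4-ol F4.
- Buffered desilylation (TBAF, AcOH, THF, 0 °C) gives (4R)-deca-6,9-diyn-4-ol F5.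
- Separately, 8 is coupled with an excess of 10 in the manner of step 4 to give 10-chloro-1-[2,4,6-tris(methoxymethoxy)phenyl]deca-5,8-diyn-1-one F6.
- A last copper-mediated coupling of the two diynes (CuI, NaI, Cs2CO3, DMF) joins C10 to C11, and the fallback comes back to the route at 22.

3. Step 4. The dichloride may undergo double substitution, the halides may scramble, and the chloride may convert sluggishly in an iodide-poor medium.
Fallback: linear chain growth instead of a C7 linchpin. It sets out from 8. Copper-mediated coupling with commercial 4-chlorobut-2-yn-1-ol (CuI, NaI, Cs2CO3, DMF), an electrophile with only one leaving group, gives 10-hydroxy-1-[2,4,6-tris(methoxymethoxy)phenyl]deca-5,8-diyn-1-one F7. An Appel reaction gives 10-bromo-1-[2,4,6-tris(methoxymethoxy)phenyl]deca-5,8-diyn-1-one F8. Coupling of this bromide with 9 (CuI, NaI, Cs2CO3, DMF) brings the fallback back to the route at 15.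

Further compounds
F1 | step 9 | (5Z,8Z,11Z)-13-hydroxy-1-[2,4,6-tris(methoxymethoxy)phenyl]trideca-5,8,11-trien-1-one | OC/C=C\C/C=C\C/C=C\CCCC(=O)c1c(OCOC)cc(OCOC)cc1OCOC
F2 | step 9 | (5Z,8Z,11Z)-13-bromo-1-[2,4,6-tris(methoxymethoxy)phenyl]trideca-5,8,11-trien-1-one | BrC/C=C\C/C=C\C/C=C\CCCC(=O)c1c(OCOC)cc(OCOC)cc1OCOC
F3 | step 9 | (5Z,8Z,11Z,17R)-17-hydroxy-1-[2,4,6-tris(methoxymethoxy)phenyl]icosa-5,8,11-trien-14-yn-1-one | CCC[C@@H](O)CC#CC/C=C\C/C=C\C/C=C\CCCC(=O)c1c(OCOC)cc(OCOC)cc1OCOC
F4 | step 8 | (4R)-10-(trimethylsilyl)deca-6,9-diyn-4-ol | CCC[C@@H](O)CC#CCC#C[Si](C)(C)C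
F5 | step 8 | (4R)-deca-6,9-diyn-4-ol | CCC[C@@H](O)CC#CCC#C
F6 | step 8 | 10-chloro-1-[2,4,6-tris(methoxymethoxy)phenyl]deca-5,8-diyn-1-one | ClCC#CCC#CCCCC(=O)c1c(OCOC)cc(OCOC)cc1OCOC
F7 | step 4 | 10-hydroxy-1-[2,4,6-tris(methoxymethoxy)phenyl]deca-5,8-diyn-1-one | OCC#CCC#CCCCC(=O)c1c(OCOC)cc(OCOC)cc1OCOC
F8 | step 4 | 10-bromo-1-[2,4,6-tris(methoxymethoxy)phenyl]deca-5,8-diyn-1-one | BrCC#CCC#CCCCC(=O)c1c(OCOC)cc(OCOC)cc1OCOC
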